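**Retrosynthetic overview**
- The hydroquinone is unmasked last from its dimethyl ether (oxidation to the quinone, then reduction); the E-enone comes from an N-methyl carboxamide by amide activation and alkenylzinc addition.
- Key disconnection: the ring-CH2–C(=O) bond. It is made by an electrochemical, nickel-catalysed amidyl-relay C–H acylation of one of two geminal methyl groups with the (Z)-aryl-pentenoic acid; this step also creates the second quaternary stereocentre.
- The cyclopentane and its first quaternary centre are bought as the anhydride of natural (+)-camphoric acid; the surplus secondary carboxyl is removed by photodecarboxylation.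
- The (Z)-acid comes from copper-catalysed opening of a β,γ-unsaturated δ-lactone by an aryl Grignard reagent.
- Rings: cyclopentane and arene are bought; the only ring formed is the δ-lactone (ring-closing metathesis, fixes the Z-olefin), which is opened again in the next step.

Assumption: the SMILES is read as (1R,2R) on the cyclopentane (ring methyls cis), Z at the aryl-side olefin and E at the enone; the camphoric anhydride, 3-methylbut-3-enoic acid and the trimethylsilyl ether of 2-methylbut-3-yn-2-ol are taken as catalogue items.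

**Route**

Step 1
Reactants: 1 (1R,5S)-1,8,8-trimethyl-3-oxabicyclo[3.2.1]octane-2,4-dione (anhydride of (1R,3S)-camphoric acid)
Product: 3 (R)-1,2,2-trimethylcyclopentane-1-carboxylic acid, via NHPI half-ester 2 (not isolated)
Conditions: N-hydroxyphthalimide, Et3N, CH2Cl2/DMF, 20 °C; then Hantzsch ester, Ru(bpy)3Cl2 (1 mol %), blue LED 450 nm, 20 °C
Reagents that add atoms: none
Why: N-hydroxyphthalimide opens the anhydride only at the unhindered secondary acyl carbon, and visible-light single-electron reduction of that redox-active ester expels CO2 to a secondary radical that takes a hydrogen atom from the Hantzsch ester (photoredox reductive decarboxylation); the bought quaternary centre is untouched.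

Step 2
Reactants: 3 (R)-1,2,2-trimethylcyclopentane-1-carboxylic acid
Product: 6 (R)-N,1,2,2-tetramethyl-N-{[4-(trifluoromethyl)benzoyl]oxy}cyclopentane-1-carboxamide, via acid chloride 4 (not isolated), via hydroxamic acid 5 (not isolated)
Conditions: (COCl)2, DMF (cat.), CH2Cl2, 0 to 20 °C; MeNHOH·HCl, Et3N, 0 to 40 °C; then 4-(trifluoromethyl)benzoyl chloride, Et3N, DMAP (cat.), 0 °C
Reagents that add atoms: N-methylhydroxylamine hydrochloride, CNO.Cl; 4-(trifluoromethyl)benzoyl chloride, O=C(Cl)c1ccc(cc1)C(F)(F)F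
Why: Acid chloride formation, N-acylation of the small alpha-effect nucleophile and O-aroylation (Schotten–Baumann-type acyl substitutions) install a reducible N–O bond without touching the stereocentre.

Step 3
Reactants: 7 4-methoxy-2-methylphenol
Product: 8 2-bromo-4-methoxy-6-methylphenol
Conditions: N-bromosuccinimide, CH2Cl2, -20 to 0 °C, dark
Reagents that add atoms: N-bromosuccinimide, O=C1CCC(=O)N1Br
Why: Electrophilic aromatic bromination goes to the only free position ortho to the phenol OH (para is blocked by OMe), which fixes the substitution pattern of the arene.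

Step 4
Reactants: 8 2-bromo-4-methoxy-6-methylphenol
Product: 9 1-bromo-2,5-dimethoxy-3-methylbenzene
Conditions: MeI, K2CO3, acetone, 56 °C
Reagents that add atoms: iodomethane, CI
Why: Williamson ether synthesis on the phenoxide gives the quinone-precursor dimethyl ether, which is inert to the organometallic and reductive steps that follow.

Step 5
Reactants: 10 3-methylbut-3-enoic acid; 11 allyl bromide
Product: 12 allyl 3-methylbut-3-enoate
Conditions: KHCO3, DMF, 20 °C
Reagents that add atoms: none
Why: SN2 O-alkylation of the carboxylate under weakly basic conditions keeps the β,γ-double bond out of conjugation.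

Step 6
Reactants: 12 allyl 3-methylbut-3-enoate
Product: 13 4-methyl-3,6-dihydro-2H-pyran-2-one
Conditions: second-generation Grubbs catalyst RuCl2(=CHPh)(PCy3)(H2IMes) (2 mol %), CH2Cl2 (0.02 M), 40 °C
Reagents that add atoms: none
Why: Ring-closing metathesis to the six-membered lactone; the ring forces the two CH2 arms of the trisubstituted olefin cis, which is the Z geometry of the target.

Step 7
Reactants: 9 1-bromo-2,5-dimethoxy-3-methylbenzene; 13 4-methyl-3,6-dihydro-2H-pyran-2-one
Product: 15 (Z)-5-(2,5-dimethoxy-3-methylphenyl)-3-methylpent-3-enoic acid, via aryl Grignard reagent 14 (not isolated)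
Conditions: Mg, LiCl, THF, 40 °C; then 13, CuBr·SMe2 (10 mol %), THF, -40 to 0 °C; 1 M HCl
Reagents that add atoms: none
Why: Copper-catalysed SN2 allylic substitution: the aryl cuprate displaces the allylic carboxylate at the primary carbon (SN2' would have to build a quaternary centre), opening the lactone with retention of the ring-derived Z geometry.

Step 8
Reactants: 6 (R)-N,1,2,2-tetramethyl-N-{[4-(trifluoromethyl)benzoyl]oxy}cyclopentane-1-carboxamide; 15 (Z)-5-(2,5-dimethoxy-3-methylphenyl)-3-methylpent-3-enoic acid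
Product: 17 (1R,2R)-2-[(Z)-6-(2,5-dimethoxy-3-methylphenyl)-4-methyl-2-oxohex-4-en-1-yl]-N,1,2-trimethylcyclopentane-1-carboxamide, via mixed carbonic anhydride 16 (not isolated)
Conditions: 15, Boc2O, MgCl2, MeCN, 20 °C; then 6, NiBr2(dme) (10 mol %), 4,4'-di-tert-butyl-2,2'-bipyridine (12 mol %), nBu4NBr, MeCN, undivided cell, zinc anode, nickel-foam cathode, 4 mA constant current, 2.5 F/mol, 20 °C
Reagents that add atoms: none
Why: Proposed new method: zerovalent nickel from the cathode adds oxidatively to the mixed anhydride 16 to give an acyl complex of divalent nickel, while monovalent nickel (or the cathode) passes one electron into the weak N–O bond of 6 and releases aroate plus an N-methyl amidyl radical; this radical takes a hydrogen atom through a six-membered transition state (1,5-hydrogen atom transfer of the Hofmann–Löffler–Freytag type) and can only reach the C2 methyl cis to the carboxamide (the trans methyl and the ring CH2 groups are out of range), so the bought C1 centre decides which geminal methyl reacts and fixes the new quaternary centre as R; the neopentyl radical is trapped by the acyl–nickel species and reductive elimination from trivalent nickel forms the CH2–C(=O) bond under base-free conditions that should spare the β,γ-olefin and the electron-rich arene; the closest known reaction types are nickel-catalysed (electro)reductive ketone synthesis from alkyl halides or redox-active esters with anhydrides and amidyl-relay γ-C–H alkylation, but an N-acyloxy amide has not been used as the relay partner of an acyl electrophile.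

Step 9
Reactants: 17 (1R,2R)-2-[(Z)-6-(2,5-dimethoxy-3-methylphenyl)-4-methyl-2-oxohex-4-en-1-yl]-N,1,2-trimethylcyclopentane-1-carboxamide; 18 trimethyl[(2-methylbut-3-yn-2-yl)oxy]silane
Product: 23 (E)-1-{(1R,2R)-2-[(Z)-6-(2,5-dimethoxy-3-methylphenyl)-4-methyl-2-oxohex-4-en-1-yl]-1,2-dimethylcyclopentyl}-4-hydroxy-4-methylpent-2-en-1-one, via alkenylzirconocene 19 (not isolated), via alkenylzinc 20 (not isolated), via imidoyl triflate 21 (not isolated), via ketimine 22 (not isolated)
Conditions: 18 (2.2 equiv), Cp2Zr(H)Cl (2.0 equiv), CH2Cl2, 20 °C; Me2Zn, -65 °C; separately 17, Tf2O (1.1 equiv), 2-fluoropyridine (1.2 equiv), CH2Cl2, -78 to 0 °C; combine at -78 °C, then 0 °C; 0.5 M HCl, THF, 20 °C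
Reagents that add atoms: water, O
Why: Tf2O/2-fluoropyridine turns the secondary amide into an imidoyl triflate that accepts the alkenylzinc once (syn-hydrozirconation then Zr-to-Zn transmetalation gives the E-alkenyl group) while the uncatalysed ketone is left alone, and acid hydrolysis of the ketimine and the silyl ether gives the E-enone (electrophilic amide activation with organozinc addition).

Step 10
Reactants: 23 (E)-1-{(1R,2R)-2-[(Z)-6-(2,5-dimethoxy-3-methylphenyl)-4-methyl-2-oxohex-4-en-1-yl]-1,2-dimethylcyclopentyl}-4-hydroxy-4-methylpent-2-en-1-one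
Product: 25 (E)-1-{(1R,2R)-2-[(Z)-6-(2,5-dihydroxy-3-methylphenyl)-4-methyl-2-oxohex-4-en-1-yl]-1,2-dimethylcyclopentyl}-4-hydroxy-4-methylpent-2-en-1-one, via quinone 24 (not isolated)
Conditions: (NH4)2Ce(NO3)6 (2.5 equiv), MeCN/H2O 2:1, 0 °C, 15 min; then aq. Na2S2O4, EtOAc, 20 °C, argon
Reagents that add atoms: water, O
Why: Oxidative demethylation of the 1,4-dimethoxyarene gives the p-quinone, which dithionite reduces at once to the hydroquinone; neither reagent touches the enone, the skipped olefin or the two stereocentres.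

**Compound list**

1 | (1R,5S)-1,8,8-trimethyl-3-oxabicyclo[3.2.1]octane-2,4-dione (anhydride of (1R,3S)-(+)-camphoric acid) | C[C@]12CC[C@H](C(=O)OC1=O)C2(C)C | starting material
2 | (1R,3S)-3-{[(1,3-dioxoisoindolin-2-yl)oxy]carbonyl}-1,2,2-trimethylcyclopentane-1-carboxylic acid | C[C@@]1(C(=O)O)CC[C@H](C(=O)ON2C(=O)c3ccccc3C2=O)C1(C)C | intermediate
3 | (R)-1,2,2-trimethylcyclopentane-1-carboxylic acid | C[C@@]1(C(=O)O)CCCC1(C)C | intermediate
4 | (R)-1,2,2-trimethylcyclopentane-1-carbonyl chloride | C[C@@]1(C(=O)Cl)CCCC1(C)C | intermediate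
5 | (R)-N-hydroxy-N,1,2,2-tetramethylcyclopentane-1-carboxamide | C[C@@]1(C(=O)N(C)O)CCCC1(C)C | intermediate
6 | (R)-N,1,2,2-tetramethyl-N-{[4-(trifluoromethyl)benzoyl]oxy}cyclopentane-1-carboxamide | C[C@@]1(C(=O)N(C)OC(=O)c2ccc(cc2)C(F)(F)F)CCCC1(C)C | intermediate
7 | 4-methoxy-2-methylphenol | COc1ccc(O)c(C)c1 | starting material
8 | 2-bromo-4-methoxy-6-methylphenol | COc1cc(C)c(O)c(Br)c1 | intermediate
9 | 1-bromo-2,5-dimethoxy-3-methylbenzene | COc1cc(C)c(OC)c(Br)c1 | intermediate
10 | 3-methylbut-3-enoic acid | CC(=C)CC(=O)O | starting material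
11 | allyl bromide | C=CCBr | starting material
12 | allyl 3-methylbut-3-enoate | CC(=C)CC(=O)OCC=C | intermediate
13 | 4-methyl-3,6-dihydro-2H-pyran-2-one | CC1=CCOC(=O)C1 | intermediate
14 | (2,5-dimethoxy-3-methylphenyl)magnesium bromide | COc1cc(C)c(OC)c([Mg]Br)c1 | intermediate
15 | (Z)-5-(2,5-dimethoxy-3-methylphenyl)-3-methylpent-3-enoic acid | C/C(=C/Cc1cc(OC)cc(C)c1OC)CC(=O)O | intermediate
16 | tert-butyl carbonic (Z)-5-(2,5-dimethoxy-3-methylphenyl)-3-methylpent-3-enoic anhydride | C/C(=C/Cc1cc(OC)cc(C)c1OC)CC(=O)OC(=O)OC(C)(C)C | intermediate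
17 | (1R,2R)-2-[(Z)-6-(2,5-dimethoxy-3-methylphenyl)-4-methyl-2-oxohex-4-en-1-yl]-N,1,2-trimethylcyclopentane-1-carboxamide | C/C(=C/Cc1cc(OC)cc(C)c1OC)CC(=O)C[C@@]1(C)CCC[C@@]1(C)C(=O)NC | intermediate
18 | trimethyl[(2-methylbut-3-yn-2-yl)oxy]silane | C#CC(C)(C)O[Si](C)(C)C | starting material
19 | chlorobis(cyclopentadienyl)[(E)-3-methyl-3-(trimethylsilyloxy)but-1-en-1-yl]zirconium | Cl[Zr](/C=C/C(C)(C)O[Si](C)(C)C)(C1C=CC=C1)C1C=CC=C1 | intermediate
20 | methyl[(E)-3-methyl-3-(trimethylsilyloxy)but-1-en-1-yl]zinc | C[Zn]/C=C/C(C)(C)O[Si](C)(C)C | intermediate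
21 | imidoyl triflate of 17 [(1R,2R)-N-methyl carboximidoyl trifluoromethanesulfonate] | C/C(=C/Cc1cc(OC)cc(C)c1OC)CC(=O)C[C@@]1(C)CCC[C@@]1(C)C(OS(=O)(=O)C(F)(F)F)=NC | intermediate
22 | (E)-1-{(1R,2R)-2-[(Z)-6-(2,5-dimethoxy-3-methylphenyl)-4-methyl-2-oxohex-4-en-1-yl]-1,2-dimethylcyclopentyl}-N,4-dimethyl-4-(trimethylsilyloxy)pent-2-en-1-imine | C/C(=C/Cc1cc(OC)cc(C)c1OC)CC(=O)C[C@@]1(C)CCC[C@@]1(C)C(=NC)/C=C/C(C)(C)O[Si](C)(C)C | intermediate
23 | (E)-1-{(1R,2R)-2-[(Z)-6-(2,5-dimethoxy-3-methylphenyl)-4-methyl-2-oxohex-4-en-1-yl]-1,2-dimethylcyclopentyl}-4-hydroxy-4-methylpent-2-en-1-one | C/C(=C/Cc1cc(OC)cc(C)c1OC)CC(=O)C[C@@]1(C)CCC[C@@]1(C)C(=O)/C=C/C(C)(C)O | intermediate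
24 | 2-{(Z)-6-[(1R,2R)-2-((E)-4-hydroxy-4-methylpent-2-enoyl)-1,2-dimethylcyclopentyl]-3-methyl-5-oxohex-2-en-1-yl}-6-methylcyclohexa-2,5-diene-1,4-dione | C/C(=C/CC1=CC(=O)C=C(C)C1=O)CC(=O)C[C@@]1(C)CCC[C@@]1(C)C(=O)/C=C/C(C)(C)O | intermediate
25 | (E)-1-{(1R,2R)-2-[(Z)-6-(2,5-dihydroxy-3-methylphenyl)-4-methyl-2-oxohex-4-en-1-yl]-1,2-dimethylcyclopentyl}-4-hydroxy-4-methylpent-2-en-1-one | C/C(=C/Cc1cc(O)cc(C)c1O)CC(=O)C[C@@]1(C)CCC[C@@]1(C)C(=O)/C=C/C(C)(C)O | target

**Step count and risks**

Total steps: 10. Longest linear sequence: 6 (steps 3, 4, 7, 8, 9, 10; the lactone branch 5, 6, 7, 8, 9, 10 is equally long).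

The three steps most likely to fail:

Step 8 (the proposed new relay acylation). The amidyl radical may be reduced to the plain amide before the hydrogen shift, nickel may insert into the N–O bond in a two-electron sense, or the β,γ-unsaturated acyl–nickel species may lose CO to an allyl complex. The fallback uses known chemistry and separates halogenation from coupling. It sets out from 3: SOCl2 then MeNH2 gives (R)-N,1,2,2-tetramethylcyclopentane-1-carboxamide F1; tert-butyl hypobromite gives (R)-N-bromo-N,1,2,2-tetramethylcyclopentane-1-carboxamide F2; irradiation at 365 nm in PhCF3 brings about the Hofmann–Löffler–Freytag bromine shift to (1R,2S)-2-(bromomethyl)-N,1,2-trimethylcyclopentane-1-carboxamide F3, with the same cis-methyl selectivity; a nickel-catalysed reductive acylation of this neopentyl bromide with 15 (Boc2O, MgCl2, Zn, NiBr2(dme), 4,4'-di-tert-butyl-2,2'-bipyridine, DMA) comes back to the route at 17.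

Step 9. The imidoyl triflate sits between two quaternary carbons, and the δ-ketone oxygen may trap it before the alkenylzinc arrives. The fallback goes through the aldehyde oxidation level and sets out from 17: Tf2O, 2-fluoropyridine, then Et3SiH and aqueous citric acid give (1R,2R)-2-[(Z)-6-(2,5-dimethoxy-3-methylphenyl)-4-methyl-2-oxohex-4-en-1-yl]-1,2-dimethylcyclopentane-1-carbaldehyde F4; 18 is turned by Cp2Zr(H)Cl, I2 and dilute HCl into (E)-4-iodo-2-methylbut-3-en-2-ol F5; a Nozaki–Hiyama–Kishi coupling of F4 and F5 (CrCl2, catalytic NiCl2, DMF), which adds to the aldehyde and not the ketone, gives (E)-1-{(1R,2R)-2-[(Z)-6-(2,5-dimethoxy-3-methylphenyl)-4-methyl-2-oxohex-4-en-1-yl]-1,2-dimethylcyclopentyl}-4-methylpent-2-ene-1,4-diol F6 as a mixture of carbinol epimers; Dess–Martin periodinane oxidises the secondary allylic alcohol and comes back to the route at 23.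

Step 7. The aryl copper species may attack the lactone carbonyl, enolise the lactone or react SN2'. The fallback makes the aryl–CH2 bond by phenoxide C-alkylation and sets out from 13 (with 7): BBr3 in CH2Cl2 then MeOH opens the lactone to methyl (Z)-5-bromo-3-methylpent-3-enoate F7; the sodium phenoxide of 7 (NaH, toluene) is C-allylated at its only free ortho position to give methyl (Z)-5-(2-hydroxy-5-methoxy-3-methylphenyl)-3-methylpent-3-enoate F8; MeI and K2CO3 give methyl (Z)-5-(2,5-dimethoxy-3-methylphenyl)-3-methylpent-3-enoate F9; LiOH in THF/H2O comes back to the route at 15.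

**Further compounds**

F1 | step 8 | (R)-N,1,2,2-tetramethylcyclopentane-1-carboxamide | C[C@@]1(C(=O)NC)CCCC1(C)C
F2 | step 8 | (R)-N-bromo-N,1,2,2-tetramethylcyclopentane-1-carboxamide | C[C@@]1(C(=O)N(C)Br)CCCC1(C)C
F3 | step 8 | (1R,2S)-2-(bromomethyl)-N,1,2-trimethylcyclopentane-1-carboxamide | BrC[C@@]1(C)CCC[C@@]1(C)C(=O)NC
F4 | step 9 | (1R,2R)-2-[(Z)-6-(2,5-dimethoxy-3-methylphenyl)-4-methyl-2-oxohex-4-en-1-yl]-1,2-dimethylcyclopentane-1-carbaldehyde | C/C(=C/Cc1cc(OC)cc(C)c1OC)CC(=O)C[C@@]1(C)CCC[C@@]1(C)C=O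
F5 | step 9 | (E)-4-iodo-2-methylbut-3-en-2-ol | CC(C)(O)/C=C/I
F6 | step 9 | (E)-1-{(1R,2R)-2-[(Z)-6-(2,5-dimethoxy-3-methylphenyl)-4-methyl-2-oxohex-4-en-1-yl]-1,2-dimethylcyclopentyl}-4-methylpent-2-ene-1,4-diol (carbinol epimers) | C/C(=C/Cc1cc(OC)cc(C)c1OC)CC(=O)C[C@@]1(C)CCC[C@@]1(C)C(O)/C=C/C(C)(C)O
F7 | step 7 | methyl (Z)-5-bromo-3-methylpent-3-enoate | C/C(=C/CBr)CC(=O)OC
F8 | step 7 | methyl (Z)-5-(2-hydroxy-5-methoxy-3-methylphenyl)-3-methylpent-3-enoate | C/C(=C/Cc1cc(OC)cc(C)c1O)CC(=O)OC
F9 | step 7 | methyl (Z)-5-(2,5-dimethoxy-3-methylphenyl)-3-methylpent-3-enoate | C/C(=C/Cc1cc(OC)cc(C)c1OC)CC(=O)OC
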